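Amounts first: the flask was charged with 0.10 M starting material and 0.0500 M protic impurity, so the impurity is the smaller charge and its ledger is short.

| flask | starting material | protic impurity | remark | time |
|---|---|---|---|---|
| alpha | 0.050 M | 0.050 M | run made earlier |  |
| gamma | 0.075 M | 0.050 M | run made earlier |  |
| flask | 0.10 M | 0.0500 M |  | 2.5 d |

| run | time / h | target / % | starting material / % |
|---|---|---|---|
| alpha | 1.33 | 28.8 | 61.5 |
| alpha | 3.00 | 44.8 | 35.5 |
| alpha | 6.00 | 48.0 | 11.6 |
| alpha | 12.0 | 45.6 | 2.4 |
| alpha | 25.0 | 39.4 | 0 |
| alpha | 50.0 | 41.0 | 0 |
| gamma | 1.33 | 28.8 | 63.1 |
| gamma | 3.00 | 43.5 | 34.0 |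
| gamma | 6.00 | 48.4 | 12.9 |
| gamma | 12.0 | 42.0 | 2.6 |
| gamma | 25.0 | 39.9 | 0 |
| gamma | 50.0 | 39.1 | 0 |

(each reading ± 1 percentage point)

- percent here means starting material units held: one side product counts as two
- reactions considered so far: starting material <-> other conformer; starting material -> target; other conformer -> isomer of the product; target <-> isomer of the product; other conformer + protic impurity -> quenched substrate; starting material + target -> side product

- time, not beyond 2.5 d, at which the flask holds most target
- the amount of target, in percent of the starting material charged, at that time

I call 0.500 the cover, the moles of protic impurity charged per mole of starting material charged. Of the reactions considered, one draws on the impurity: other conformer + protic impurity → quenched substrate, mole for mole. Each mole charged therefore stands in one of two columns: [protic impurity] + [quenched substrate] equals the [protic impurity] charged. In percent, the share of impurity spent is the quenched substrate, counted on the starting material charged, divided by the cover. In this flask the quenched substrate cannot pass 50.0% of the starting material charged.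

The cover was 1.00 in the alpha run and 0.667 in the gamma run. Their target readings at 6.00 h were 48.0% and 48.4%, a gap of 0.4 percentage points against a scatter of 1 point. So I expected this flask's peak near those readings.

The forecast gave 48.5% (45.5% to 51.5%) at 0.22 d (0.16 d to 0.27 d), saying: “These effects roughly offset, so I expect about the same peak.”

The flask peaked at 0.230 d with 49.4% target, inside both ranges.

    starting material ⇌ other conformer (K = 3.00, k = 1.40 × 10⁻⁵ s⁻¹)
    starting material → target (k = 8.30 × 10⁻⁵ s⁻¹)
    other conformer → isomer of the product (k = 2.30 × 10⁻⁵ s⁻¹)
    target ⇌ isomer of the product (K = 1.20, k = 3.50 × 10⁻⁵ s⁻¹)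
    other conformer + protic impurity → quenched substrate (k = 0.00110 L mol⁻¹ s⁻¹)
    starting material + target → side product (k = 9.60 × 10⁻⁵ L mol⁻¹ s⁻¹)

In the flask, the relaxation half-life of target and isomer of the product, 0.125 d, is short against the 2.5 d allowed. Target fell from its peak to 38.6% by 1.25 d, beside 46.1% isomer of the product, and stood at 38.5% at the end. There the flask's 9.07% quenched substrate, divided by the cover, means 18.1% of the impurity spent and 82% left, while starting material, the limiting reagent, stood at 0%. The neighbour flask with 0.40 M starting material has a cover of 0.125, so its 7.43% quenched substrate means 59.4% of its impurity spent, and its target peaked at 42.6%.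

The data stem from a simulated flask for an exercise; scatter was added.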